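**Retrosynthetic overview**

1. Ring letters: A = prenylated cyclohexenedione with its fused dimethylpyran; B = spiro 1,3-dioxan-4-one; C = cyclohexenone ring of the cage (enoate C=C, bridgehead C–OH, bridging C=O, O-substituted quaternary carbon carrying the prenyl group, O-substituted bridgehead); D = oxolane; E = saturated six-membered ring of the bicyclo[2.2.2]octene.
2. Ring C is closed last, by the bond between the enoate β-carbon and the bridgehead carbinol carbon. Enabling feature: in ring C the carbinol carbon is the only enolisable α-carbon of the bridging ketone (the other α-carbon is the quaternary carbon shared with ring D) and also the γ-carbon of the ring B lactone, so ring C holds a 1,5-dicarbonyl (aldol-condensation) retron with the enoate β-carbon at aldehyde level. An allyl carboxylate blocks this carbon until ring B exists and then leaves as CO2.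
3. Ring B: acid-catalysed union of methoxyquinone 7 (ring A with pyran) and β-hydroxy acid 20 at the spiro ketal carbon. The prenyl group on ring D is carried as allyl and completed by cross-metathesis after the cage is closed.
4. Ring E: Michael–Dieckmann annulation of allyl acrylate on 3-oxooxolane 13 (ring D from a diazo O–H insertion). The only stereocentre set by catalysis is the quaternary carbon of 13; the three other cage centres are relayed from it.
5. Order of ring formation: pyran on ring A (step 2), ring D (step 5), ring E (step 7), ring B (step 11), ring C (step 12).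

Key step: step 12

Assumption: the natural configuration at the spiro ketal carbon and at the adjacent prenyl-bearing CH of ring A is taken to be the thermodynamically preferred one, reached by reversible acid-catalysed ketal exchange and enolisation (steps 11 and 12).

**Route**

Step 1
Reactants: 1 2,6-dimethoxy-1,4-benzoquinone
Product: 2 2-hydroxy-6-methoxy-1,4-benzoquinone
Conditions: NaOH (1.05 equiv), THF/H2O, 0 °C; then 1 M HCl
Reagents that add atoms: sodium hydroxide, [Na+].[OH-]
Why: Addition–elimination of hydroxide at one of the two equivalent vinylogous ester carbons (vinylogous saponification) should stop after one exchange, because the hydroxyquinone anion formed resists a second attack.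

Step 2
Reactants: 2 2-hydroxy-6-methoxy-1,4-benzoquinone; 3 3-methylbut-2-enal
Product: 4 7-methoxy-2,2-dimethyl-2H-chromene-5,8-dione
Conditions: ethylenediammonium diacetate (10 mol %), PhMe, 60 °C
Reagents that add atoms: none
Why: Knoevenagel condensation at the nucleophilic quinone carbon next to the hydroxyl followed by oxa-6π electrocyclisation (formal [3+3] annulation, as in the lawsone-to-pyranonaphthoquinone series) should give the para-quinone-fused 2,2-dimethylpyran.

Step 3
Reactants: 4 7-methoxy-2,2-dimethyl-2H-chromene-5,8-dione; 5 tributyl(3-methylbut-2-en-1-yl)stannane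
Product: 7 7-methoxy-2,2-dimethyl-6-(3-methylbut-2-en-1-yl)-2H-chromene-5,8-dione, via hydroquinone 6 (not isolated)
Conditions: BF3·OEt2 (1.2 equiv), CH2Cl2, −78 → −20 °C; then Ag2O, Et2O, 23 °C
Reagents that add atoms: none
Why: Lewis-acid-mediated addition of the allylic stannane to the quinone (Naruta–Maruyama prenylation: carbonyl addition, then [3,3] shift) should place the prenyl group on the only free ring carbon, and Ag2O returns the hydroquinone to the quinone.

Step 4
Reactants: 8 ethyl 2-diazo-3-oxobutanoate; 9 acetone
Product: 10 ethyl 2-diazo-5-hydroxy-5-methyl-3-oxohexanoate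
Conditions: TiCl4 (1.1 equiv), Et3N (1.2 equiv), CH2Cl2, −78 °C; then 9 (3 equiv), −78 °C
Reagents that add atoms: none
Why: Titanium enolate aldol addition of the methyl ketone terminus to acetone should give the tertiary aldol, since the diazo carbon cannot enolise.

Step 5
Reactants: 10 ethyl 2-diazo-5-hydroxy-5-methyl-3-oxohexanoate
Product: 11 ethyl 5,5-dimethyl-3-oxooxolane-2-carboxylate (racemic)
Conditions: Rh2(OAc)4 (1 mol %), CH2Cl2, 40 °C
Reagents that add atoms: none
Why: Intramolecular O–H insertion of the dirhodium carbenoid into the tertiary alcohol closes ring D as a 3-oxooxolane; the new centre is an enolisable β-keto ester carbon, so its configuration does not matter here.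

Step 6
Reactants: 11 ethyl 5,5-dimethyl-3-oxooxolane-2-carboxylate; 12 prop-2-en-1-yl acetate
Product: 13 ethyl (2R)-5,5-dimethyl-3-oxo-2-(prop-2-en-1-yl)oxolane-2-carboxylate
Conditions: Pd2(dba)3·CHCl3 (2.5 mol %), (R,R)-DACH-phenyl Trost ligand (7.5 mol %), 1,1,3,3-tetramethylguanidine (1.1 equiv), PhMe, 0 °C
Reagents that add atoms: none
Why: Trost asymmetric allylic alkylation (Tsuji–Trost reaction) of the stabilised β-keto ester enolate sets the O,C-substituted quaternary carbon, the one stereocentre set by catalysis, through face discrimination in the chiral ligand pocket (the ligand antipode is used if the sense of induction proves opposite).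

Step 7
Reactants: 13 ethyl (2R)-5,5-dimethyl-3-oxo-2-(prop-2-en-1-yl)oxolane-2-carboxylate; 14 prop-2-en-1-yl prop-2-enoate
Product: 16 prop-2-en-1-yl (1S,5R)-7,7-dimethyl-4,8-dioxo-5-(prop-2-en-1-yl)-6-oxabicyclo[3.2.1]octane-3-carboxylate (C3 epimers and enol), via Michael adduct 15 (not isolated)
Conditions: LiN(SiMe3)2 (1.1 equiv), THF, −78 °C; 14; then LiN(SiMe3)2 (1.1 equiv), −78 → 0 °C; AcOH
Reagents that add atoms: none
Why: Michael addition of the only possible ketone enolate to the acrylate, then Dieckmann condensation onto the ethyl ester (Michael–Dieckmann annulation), closes ring E as a bridged β-keto ester; only the epimer with the propanoate chain cis to the ester can cyclise and the α-keto CH equilibrates under the basic conditions, so the ring-fusion CH is relayed from the quaternary centre, and the product enolate is the thermodynamic sink.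

Step 8
Reactants: 16 bridged β-keto ester; 17 methyl 3,3-dimethoxypropanoate
Product: 18 prop-2-en-1-yl (1R,5R,8S)-8-hydroxy-7,7-dimethyl-4-oxo-5-(prop-2-en-1-yl)-8-(1,1,3-trimethoxy-3-oxopropan-2-yl)-6-oxabicyclo[3.2.1]octane-3-carboxylate (epimers at C3 and at the side-chain CH)
Conditions: 16, LiN(SiMe3)2 (1.05 equiv), THF, −78 °C; then lithium enolate of 17 (17, LiN(i-Pr)2, THF, −78 °C; 1.5 equiv), −78 °C; AcOH at −78 °C
Reagents that add atoms: none
Why: Aldol addition of the ester enolate to the strained, non-enolisable bridging ketone, with the β-keto ester masked as its enolate, should occur over the flattened three-carbon bridge and anti to the gem-dimethyl group of the oxolane bridge, which puts the new side chain syn to ring E as the cage requires.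

Step 9
Reactants: 18 aldol adduct (methyl ester)
Product: 19 2-[(1R,5R,8S)-8-hydroxy-7,7-dimethyl-4-oxo-5-(prop-2-en-1-yl)-3-(prop-2-en-1-yloxycarbonyl)-6-oxabicyclo[3.2.1]octan-8-yl]-3,3-dimethoxypropanoic acid
Conditions: LiOH·H2O (4 equiv), THF/H2O 3:1, 0 → 23 °C; then 1 M HCl to pH 4, 0 °C
Reagents that add atoms: lithium hydroxide, [Li+].[OH-]
Why: Saponification of the methyl ester should be selective because the allyl β-keto ester is present as its unreactive lithium enolate.

Step 10
Reactants: 19 acid
Product: 20 2-[(1R,5R,8S)-3,8-dihydroxy-7,7-dimethyl-4-oxo-5-(prop-2-en-1-yl)-3-(prop-2-en-1-yloxycarbonyl)-6-oxabicyclo[3.2.1]octan-8-yl]-3,3-dimethoxypropanoic acid (C3 epimers)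
Conditions: O2 (1 atm), Cs2CO3 (2.5 equiv), P(OEt)3 (2 equiv), DMSO, 23 °C; then 1 M HCl to pH 4, 0 °C
Reagents that add atoms: dioxygen, O=O
Why: α-Hydroxylation of the β-keto ester enolate with O2 (hydroperoxide reduced in situ by the phosphite) installs the future bridgehead oxygen and makes that carbon quaternary and non-enolisable; its configuration is erased again in step 12.

Step 11
Reactants: 20 hydroxy acid; 7 methoxyquinone
Product: 21 dispiro ketal lactone: ring B (1,3-dioxan-4-one) spiro-fused to ring A at the ketal carbon and to the one-carbon bridge of the oxabicycle, carrying a 5-(methoxymethylidene) group; the oxabicycle keeps the 3-hydroxy-3-(allyloxycarbonyl)-4-oxo unit and the 5-allyl group (C3 epimers)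
Conditions: CSA (0.2 equiv), 5 Å MS, PhMe, 50 °C
Reagents that add atoms: none
Why: Acid-catalysed acetal exchange (1,3-dioxan-4-one formation from a β-hydroxy acid and an enol ether, here the vinylogous methyl ester of the quinone, by conjugate addition and loss of methanol) builds ring B and joins the two fragments at the fully substituted spiro carbon; the same acid turns the β,β-dimethoxy ester into the methoxymethylidene lactone, and the spiro centre and the adjacent enolisable CH should settle thermodynamically (prenyl trans to the bulky cage oxygen).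

Step 12
Reactants: 21 dispiro ketal lactone
Product: 24 C-allyl analogue of the target (cage closed; prop-2-en-1-yl in place of the prenyl group on the quaternary carbon of ring D; all six stereocentres as in 26), via β-keto acid 22 (not isolated), via α-ketol 23 (not isolated)
Conditions: Pd(PPh3)4 (5 mol %), sodium 2-ethylhexanoate (1.1 equiv), CH2Cl2, 23 °C; then CSA (1.6 equiv), 4 Å MS, PhMe, 23 → 60 °C
Reagents that add atoms: none
Why: Proposed new method: zerovalent palladium ionises the allyl ester, 2-ethylhexanoate takes up the allyl group, and on acidification the α-hydroxy β-keto acid 22 loses CO2 to deliver the enol (enediol) of the bridging ketone at exactly the carbon that had been blocked. In the same acid the methoxymethylidene lactone is protonated at its α-carbon to an oxocarbenium ion, the enol attacks this aldehyde-level carbon, and the β-methoxy lactone formed loses methanol through the lactone enol (α-H and OMe are held syn-periplanar on the new bridge) to give the enoate. The closest known reactions are the Tsuji decarboxylation of allyl β-keto esters, decarboxylative aldol additions of β-keto acids and Prins-type cyclisations of vinylogous carbonates, followed by an aldol-type dehydration. The one new C–C bond closes ring C and with it the second six-membered ring of the bicyclo[2.2.2]octene: a six-membered exo-trig attack on the C=O+ carbon that hangs from the sp3 lactone α-carbon, chosen because attack on the planar enol ether itself would have to come within the plane of the double bond. The bridgehead carbinol centre is set by the tether: the electrophile sits on the one-carbon bridge and can reach the enol only from that face, so the hydroxyl points outwards as in the target. Needed are attack by the carbinol end and not the carbonyl end of the enediol (six- versus five-membered ring, no vicinal quaternary carbons) and no cation–olefin cyclisation, which is why the side chain on ring D is still allyl and not prenyl; the carboxyl lock ensures that ring C cannot close before ring B exists.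

Step 13
Reactants: 24 C-allyl analogue of the target; 25 2-methylbut-2-ene
Product: 26 CNP0222516.1 (target)
Conditions: second-generation Grubbs catalyst, RuCl2(PCy3)(H2IMes)(=CHPh) (10 mol %), 25 (excess), CH2Cl2, 40 °C
Reagents that add atoms: none
Why: Olefin cross-metathesis of the terminal allyl group with 2-methylbut-2-ene should convert only the monosubstituted alkene into the prenyl group, because the trisubstituted prenyl, chromene and enoate double bonds are unreactive and no stereocentre is touched.

**Compound list**

1 | 2,6-dimethoxy-1,4-benzoquinone | COC1=CC(=O)C=C(OC)C1=O | starting material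
2 | 2-hydroxy-6-methoxy-1,4-benzoquinone | COC1=CC(=O)C=C(O)C1=O | intermediate
3 | 3-methylbut-2-enal | CC(C)=CC=O | starting material
4 | 7-methoxy-2,2-dimethyl-2H-chromene-5,8-dione | COC1=CC(=O)C2=C(OC(C)(C)C=C2)C1=O | intermediate
5 | tributyl(3-methylbut-2-en-1-yl)stannane | CC(C)=CC[Sn](CCCC)(CCCC)CCCC | starting material
6 | 7-methoxy-2,2-dimethyl-6-(3-methylbut-2-en-1-yl)-2H-chromene-5,8-diol | COC1=C(CC=C(C)C)C(O)=C2C=CC(C)(C)OC2=C1O | intermediate
7 | 7-methoxy-2,2-dimethyl-6-(3-methylbut-2-en-1-yl)-2H-chromene-5,8-dione | COC1=C(CC=C(C)C)C(=O)C2=C(OC(C)(C)C=C2)C1=O | intermediate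
8 | ethyl 2-diazo-3-oxobutanoate | CCOC(=O)C(=[N+]=[N-])C(C)=O | starting material
9 | acetone | CC(C)=O | starting material
10 | ethyl 2-diazo-5-hydroxy-5-methyl-3-oxohexanoate | CCOC(=O)C(=[N+]=[N-])C(=O)CC(C)(C)O | intermediate
11 | ethyl 5,5-dimethyl-3-oxooxolane-2-carboxylate (racemic) | CCOC(=O)C1OC(C)(C)CC1=O | intermediate
12 | prop-2-en-1-yl acetate | CC(=O)OCC=C | starting material
13 | ethyl (2R)-5,5-dimethyl-3-oxo-2-(prop-2-en-1-yl)oxolane-2-carboxylate | CC1(C)CC(=O)[C@](CC=C)(C(=O)OCC)O1 | intermediate
14 | prop-2-en-1-yl prop-2-enoate | C=CC(=O)OCC=C | starting material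
15 | ethyl (2R)-5,5-dimethyl-3-oxo-4-[3-oxo-3-(prop-2-en-1-yloxy)propyl]-2-(prop-2-en-1-yl)oxolane-2-carboxylate (C4 epimers) | C=CCOC(=O)CCC1C(=O)[C@](CC=C)(C(=O)OCC)OC1(C)C | intermediate
16 | prop-2-en-1-yl (1S,5R)-7,7-dimethyl-4,8-dioxo-5-(prop-2-en-1-yl)-6-oxabicyclo[3.2.1]octane-3-carboxylate (C3 epimers) | C=CCOC(=O)C1C[C@H]2C(C)(C)O[C@@](CC=C)(C1=O)C2=O | intermediate
17 | methyl 3,3-dimethoxypropanoate | COC(OC)CC(=O)OC | starting material
18 | prop-2-en-1-yl (1R,5R,8S)-8-hydroxy-7,7-dimethyl-4-oxo-5-(prop-2-en-1-yl)-8-(1,1,3-trimethoxy-3-oxopropan-2-yl)-6-oxabicyclo[3.2.1]octane-3-carboxylate (epimers at C3 and side-chain CH) | C=CCOC(=O)C1C[C@H]2C(C)(C)O[C@@](CC=C)(C1=O)[C@@]2(O)C(C(OC)OC)C(=O)OC | intermediate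
19 | 2-[(1R,5R,8S)-8-hydroxy-7,7-dimethyl-4-oxo-5-(prop-2-en-1-yl)-3-(prop-2-en-1-yloxycarbonyl)-6-oxabicyclo[3.2.1]octan-8-yl]-3,3-dimethoxypropanoic acid | C=CCOC(=O)C1C[C@H]2C(C)(C)O[C@@](CC=C)(C1=O)[C@@]2(O)C(C(OC)OC)C(=O)O | intermediate
20 | 2-[(1R,5R,8S)-3,8-dihydroxy-7,7-dimethyl-4-oxo-5-(prop-2-en-1-yl)-3-(prop-2-en-1-yloxycarbonyl)-6-oxabicyclo[3.2.1]octan-8-yl]-3,3-dimethoxypropanoic acid (C3 epimers) | C=CCOC(=O)C1(O)C[C@H]2C(C)(C)O[C@@](CC=C)(C1=O)[C@@]2(O)C(C(OC)OC)C(=O)O | intermediate
21 | dispiro ketal lactone (rings A, pyran, B, D, E; methoxymethylidene on ring B; allyl α-hydroxy-β-keto ester on ring E; allyl on ring D) | CC(C)=CC[C@H]1C(=O)C2=C(OC(C)(C)C=C2)C(=O)[C@@]12OC(=O)C(=COC)[C@@]3(O2)[C@H]4CC(O)(C(=O)OCC=C)C(=O)[C@]3(CC=C)OC4(C)C | intermediate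
22 | β-keto acid from 21 (allyl ester cleaved) | CC(C)=CC[C@H]1C(=O)C2=C(OC(C)(C)C=C2)C(=O)[C@@]12OC(=O)C(=COC)[C@@]3(O2)[C@H]4CC(O)(C(=O)O)C(=O)[C@]3(CC=C)OC4(C)C | intermediate
23 | α-ketol from 22 (decarboxylated; its enol is the reacting form) | CC(C)=CC[C@H]1C(=O)C2=C(OC(C)(C)C=C2)C(=O)[C@@]12OC(=O)C(=COC)[C@@]3(O2)[C@H]4CC(O)C(=O)[C@]3(CC=C)OC4(C)C | intermediate
24 | C-allyl analogue of the target (cage closed) | CC(C)=CC[C@H]1C(=O)C2=C(OC(C)(C)C=C2)C(=O)[C@@]12OC(=O)C1=C[C@]3(O)C[C@H]4C(C)(C)O[C@@](CC=C)(C3=O)[C@@]14O2 | intermediate
25 | 2-methylbut-2-ene | CC=C(C)C | starting material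
26 | CNP0222516.1 | CC(C)=CC[C@H]1C(=O)C2=C(OC(C)(C)C=C2)C(=O)[C@@]12OC(=O)C1=C[C@]3(O)C[C@H]4C(C)(C)O[C@@](CC=C(C)C)(C3=O)[C@@]14O2 | target

**Step count and risks**

Total step count: 13. Longest linear sequence: 10 steps (steps 4 to 13, from ethyl 2-diazo-3-oxobutanoate).

Step 12 (Proposed new method). The enol delivered by decarboxylation may tautomerise before it is captured, the carbonyl end of the enediol may attack instead (five-membered ring), or the β-methoxy adduct may fail to lose methanol. The fallback uses known reactions only, sets out from 21 and returns at 24. Tsuji decarboxylation–hydrogenolysis (Pd(PPh3)4, HCO2H, Et3N) gives α-ketol 23, now isolated. Hydrolysis of the enol ether (PPTS, wet acetone) gives the α-formyl lactone F1. A titanium-mediated intramolecular aldol addition (TiCl4, i-Pr2NEt, CH2Cl2, −78 °C) gives the β-hydroxy lactone F2, in which ring C is closed. Burgess reagent then dehydrates F2 to 24.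

Step 11. The position of the intermolecular ketal-exchange equilibrium may be unfavourable, or spiro epimers may form. The fallback sets out from 7 and 20 and returns at 21. Vinylogous saponification of 7 (LiOH, THF/H2O) gives the hydroxyquinone F3. Esterification of this vinylogous acid with 20 (DCC, DMAP) gives the acyloxyquinone F4, in which the two fragments are tethered. CSA-promoted intramolecular conjugate addition of the tertiary alcohol (six-membered ring closure), with loss of methanol from the acetal, then gives 21.

Step 8. The aldol addition at the hindered bridging ketone may revert (retro-aldol), and the ester enolate may lose methoxide. The fallback sets out from 16 and 17 and returns at 18. Compound 16 is masked as its trimethylsilyl enol ether F5 (Me3SiCl, Et3N), and 17 is converted into the silyl ketene acetal F6 (LiN(i-Pr)2, Me3SiCl). A TiCl4-promoted Mukaiyama aldol addition, in which the adduct is trapped and cannot revert, followed by acidic work-up gives 18.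

Further compounds
F1 | step 12 | α-formyl lactone (enol ether of 23 hydrolysed) | CC(C)=CC[C@H]1C(=O)C2=C(OC(C)(C)C=C2)C(=O)[C@@]12OC(=O)C(C=O)[C@@]3(O2)[C@H]4CC(O)C(=O)[C@]3(CC=C)OC4(C)C
F2 | step 12 | β-hydroxy lactone (ring C closed, not yet dehydrated) | CC(C)=CC[C@H]1C(=O)C2=C(OC(C)(C)C=C2)C(=O)[C@@]12OC(=O)C1C(O)[C@]3(O)C[C@H]4C(C)(C)O[C@@](CC=C)(C3=O)[C@@]14O2
F3 | step 11 | 7-hydroxy-2,2-dimethyl-6-(3-methylbut-2-en-1-yl)-2H-chromene-5,8-dione | CC(C)=CCC1=C(O)C(=O)C2=C(C=CC(C)(C)O2)C1=O
F4 | step 11 | acyloxyquinone (ester of F3 with acid 20) | CC(C)=CCC1=C(OC(=O)C(C(OC)OC)[C@@]2(O)[C@H]3CC(O)(C(=O)OCC=C)C(=O)[C@]2(CC=C)OC3(C)C)C(=O)C2=C(C=CC(C)(C)O2)C1=O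
F5 | step 8 | trimethylsilyl enol ether of 16 | C=CCOC(=O)C1=C(O[Si](C)(C)C)[C@]2(CC=C)OC(C)(C)[C@H](C1)C2=O
F6 | step 8 | silyl ketene acetal of 17 | COC(OC)C=C(OC)O[Si](C)(C)C
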